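**Strategy.** The arene of ring B is not carried as a benzene: its carbons C4a'–C7' are stored as a 2,3,5-trisubstituted furan and C8'/C8a' as a terminal alkyne, so the crowded C3–C7' bond is made early, on a small heteroarene, by anti-selective allylboration. The route exploits the C8' phenol lying between ring-fusion carbon C8a' and C7': one gold-catalysed furan–yne isomerisation forms C4a'–C8a' and C7'–C8', delivers the furan oxygen to C8' and closes both the benzene ring and the carbocycle of ring B. Its precursor is the complete ring A tetralone carrying at C3 the furan, whose other α-carbon bears the C4'-silyloxy, C1'-dioxolane hex-5-ynyl chain.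

Key step: step 16

Remark: C3 is named S in every furan-bearing compound and R once ring B is a benzene; the spatial arrangement is the same, only the CIP ranking of its substituents changes (target: 3R,4S,4'R).

Assumption: the facial sense of the acid-catalysed allylboration in step 5 is taken from simple aryl aldehydes; it would be checked on 11 and the (R)-acid used if the sense proves opposite.

Step 1
Reactants: 1 3-bromo-5-methylphenol
Product: 2 1-(benzyloxy)-3-bromo-5-methylbenzene
Conditions: BnBr, K2CO3, DMF, rt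
Reagents that add atoms: benzyl bromide, BrCc1ccccc1
Why: Williamson etherification of the phenoxide; the benzyl ether withstands the lithium bases, the acylation and the gold step and is removed later by hydrogenolysis.

Step 2
Reactants: 2 1-(benzyloxy)-3-bromo-5-methylbenzene
Product: 5 2-(benzyloxy)-6-bromo-4-methylbenzaldehyde, via aryllithium 3 (not isolated), via lithium hemiaminal alkoxide 4 (not isolated)
Conditions: LiN(i-Pr)2 (1.1 equiv), THF, −78 °C; DMF, −78 → 0 °C; 1 M HCl
Reagents that add atoms: N,N-dimethylformamide, CN(C)C=O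
Why: Directed ortho-lithiation removes the hydrogen between bromine and the benzyloxy group, the most acidic on the ring, at a temperature where the ortho-bromo aryllithium does not lose LiBr to an aryne, and the aryllithium is formylated by DMF.

Step 3
Reactants: 6 3-methylfuran-2-carbaldehyde; 7 vinylmagnesium bromide
Product: 8 1-(3-methylfuran-2-yl)prop-2-en-1-ol (racemic)
Conditions: THF, −78 → 0 °C; sat. aq. NH4Cl
Reagents that add atoms: none
Why: Grignard 1,2-addition to the aldehyde; the racemic carbinol centre is erased in the next step.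

Step 4
Reactants: 8 1-(3-methylfuran-2-yl)prop-2-en-1-ol
Product: 9 2-[(2E)-3-(3-methylfuran-2-yl)prop-2-en-1-yl]-4,4,5,5-tetramethyl-1,3,2-dioxaborolane
Conditions: B2pin2 (1.5 equiv), Pd(MeCN)4(BF4)2 (5 mol%), DMSO/MeOH (1:1), rt
Reagents that add atoms: bis(pinacolato)diboron, CC1(C)OB(OC1(C)C)B1OC(C)(C)C(C)(C)O1
Why: Palladium-catalysed borylation of an allylic alcohol through an η3-allylpalladium intermediate that is borylated at its unsubstituted terminus, so the branched alcohol should give the conjugated linear (E)-allylboronate.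

Step 5
Reactants: 5 2-(benzyloxy)-6-bromo-4-methylbenzaldehyde; 9 (E)-3-(3-methylfuran-2-yl)allyl pinacol boronate
Product: 11 (1S,2S)-1-[2-(benzyloxy)-6-bromo-4-methylphenyl]-2-(3-methylfuran-2-yl)but-3-en-1-ol, via borate ester 10 (not isolated)
Conditions: (S)-3,3'-bis(2,4,6-triisopropylphenyl)-1,1'-binaphthyl-2,2'-diyl hydrogen phosphate (5 mol%), 4 Å MS, toluene, −30 → 0 °C; H2O
Reagents that add atoms: none
Why: Chiral-phosphoric-acid-catalysed allylboration through a closed chair (Zimmerman–Traxler) transition state: the (E)-boronate places the furyl group pseudo-equatorial, which sets C3 anti to the new C4 carbinol (cis once ring A is closed), and the (S)-acid, hydrogen-bonded to the boronate oxygen and the formyl hydrogen, is expected to direct addition to the Si face so that C4 is S.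

Step 6
Reactants: 11 (1S,2S)-1-[2-(benzyloxy)-6-bromo-4-methylphenyl]-2-(3-methylfuran-2-yl)but-3-en-1-ol
Product: 13 (1S,2S)-1-[2-(benzyloxy)-6-bromo-4-methylphenyl]-2-(3-methylfuran-2-yl)butane-1,4-diol, via alkylborane 12 (not isolated)
Conditions: 9-BBN (2.5 equiv), THF, 0 °C → rt; NaOH, H2O2, 0 °C → rt
Reagents that add atoms: hydrogen peroxide, OO
Why: Anti-Markovnikov hydroboration of the monosubstituted alkene by the bulky dialkylborane and stereoretentive C–B oxidation give the primary alcohol; furan, aryl bromide and both stereocentres are not touched (the excess borane allows for the free hydroxyl).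

Step 7
Reactants: 13 (1S,2S)-1-[2-(benzyloxy)-6-bromo-4-methylphenyl]-2-(3-methylfuran-2-yl)butane-1,4-diol
Product: 15 (4S,5S)-5-[2-(benzyloxy)-6-bromo-4-methylphenyl]-4-(3-methylfuran-2-yl)oxolan-2-one (trans lactone), via lactol 14 (not isolated)
Conditions: TEMPO (20 mol%), PhI(OAc)2 (2.5 equiv), CH2Cl2, rt
Reagents that add atoms: none
Why: Oxoammonium (TEMPO) oxidation is selective for the primary alcohol; the aldehyde is captured by the C4 hydroxyl as the five-membered lactol, which is oxidised on to the γ-lactone (oxidative lactonisation), masking the future C1 carbonyl and the C4 oxygen in one ring without touching C3 or C4.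

Step 8
Reactants: 16 succinic anhydride; 17 bis(trimethylsilyl)acetylene
Product: 18 4-oxo-6-(trimethylsilyl)hex-5-ynoic acid
Conditions: AlCl3 (2.2 equiv), CH2Cl2, 0 °C → rt; 1 M HCl
Reagents that add atoms: none
Why: Friedel–Crafts acylation of the bis-silyl alkyne with ipso-substitution of one silyl group (β-silyl-stabilised vinyl cation) opens the anhydride to the ynone acid and leaves the second silyl group as alkyne protection.

Step 9
Reactants: 18 4-oxo-6-(trimethylsilyl)hex-5-ynoic acid
Product: 20 3-{2-[(trimethylsilyl)ethynyl]-1,3-dioxolan-2-yl}propanoic acid, via silyl ester 19 (not isolated)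
Conditions: TMSOCH2CH2OTMS (3 equiv), TMSOTf (10 mol%), CH2Cl2, −78 → 0 °C; H2O
Reagents that add atoms: 1,2-bis(trimethylsilyloxy)ethane, C[Si](C)(C)OCCO[Si](C)(C)C
Why: Noyori ketalisation (silyl triflate catalysis, driven by Si–O bond formation) converts the ynone into the dioxolane under aprotic conditions that avoid conjugate addition of the diol; the carboxylic acid is silylated in the flask and freed again on aqueous work-up.

Step 10
Reactants: 15 trans lactone; 20 3-{2-[(trimethylsilyl)ethynyl]-1,3-dioxolan-2-yl}propanoic acid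
Product: 22 (4S,5S)-5-[2-(benzyloxy)-6-bromo-4-methylphenyl]-4-[3-methyl-5-(3-{2-[(trimethylsilyl)ethynyl]-1,3-dioxolan-2-yl}propanoyl)furan-2-yl]oxolan-2-one, via mixed anhydride 21 (not isolated)
Conditions: (CF3CO)2O (1.1 equiv), CH2Cl2, 0 °C; then 15, 0 °C → rt
Reagents that add atoms: none
Why: Friedel–Crafts acylation: the acyl trifluoroacetate formed from 20 acylates the electron-rich 2,3-dialkylfuran at its only free α-position (the future C4a') without a Lewis acid, conditions under which lactone, benzyl ether, aryl bromide and the propargylic dioxolane should persist, and the 2-acylfuran formed is deactivated towards a second acylation.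

Step 11
Reactants: 22 furyl ketone lactone
Product: 23 (4S,5S)-5-[2-(benzyloxy)-6-bromo-4-methylphenyl]-4-{5-[(1R)-1-hydroxy-3-{2-[(trimethylsilyl)ethynyl]-1,3-dioxolan-2-yl}propyl]-3-methylfuran-2-yl}oxolan-2-one
Conditions: RuCl[(R,R)-TsDPEN](p-cymene) (2 mol%), HCO2H/Et3N (5:2), CH2Cl2, rt
Reagents that add atoms: none
Why: Noyori asymmetric transfer hydrogenation of a 2-acylfuran: in the ruthenium hydride–amine transition state the furan ring takes the place of the aryl group of an aryl alkyl ketone, so the (R,R)-ligand should deliver hydride to give the (R)-carbinol at C4' under catalyst control, far from the lactone stereocentres.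

Step 12
Reactants: 23 (R)-furyl carbinol lactone
Product: 24 (3S,4S)-4-[2-(benzyloxy)-6-bromo-4-methylphenyl]-4-hydroxy-3-{5-[(1R)-1-hydroxy-3-{2-[(trimethylsilyl)ethynyl]-1,3-dioxolan-2-yl}propyl]-3-methylfuran-2-yl}-N-methoxy-N-methylbutanamide
Conditions: MeNH(OMe)·HCl (4 equiv), i-PrMgCl (9 equiv), THF, −20 → 0 °C; sat. aq. NH4Cl
Reagents that add atoms: N,O-dimethylhydroxylamine hydrochloride, CNOC.Cl
Why: Aminolysis of the γ-lactone by the magnesium amide of N,O-dimethylhydroxylamine (Weinreb amide formation) releases the C4 hydroxyl and turns the future C1 into an acyl donor that cannot over-add; no stereocentre is affected and the crude amide is silylated without delay so that it cannot relactonise.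

Step 13
Reactants: 24 dihydroxy Weinreb amide
Product: 25 (3S,4S)-4-[2-(benzyloxy)-6-bromo-4-methylphenyl]-4-[(tert-butyldimethylsilyl)oxy]-3-{5-[(1R)-1-[(tert-butyldimethylsilyl)oxy]-3-{2-[(trimethylsilyl)ethynyl]-1,3-dioxolan-2-yl}propyl]-3-methylfuran-2-yl}-N-methoxy-N-methylbutanamide
Conditions: TBSOTf (3 equiv), 2,6-lutidine (5 equiv), CH2Cl2, −78 → 0 °C
Reagents that add atoms: tert-butyldimethylsilyl trifluoromethanesulfonate, CC(C)(C)[Si](C)(C)OS(=O)(=O)C(F)(F)F
Why: Silyl triflate with a hindered pyridine base silylates both secondary alcohols, including the crowded benzylic C4 hydroxyl, which blocks relactonisation and removes every O–H before the organolithium and gold steps.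

Step 14
Reactants: 25 bis-silyl Weinreb amide
Product: 28 (3S,4S)-5-(benzyloxy)-4-[(tert-butyldimethylsilyl)oxy]-3-{5-[(1R)-1-[(tert-butyldimethylsilyl)oxy]-3-{2-[(trimethylsilyl)ethynyl]-1,3-dioxolan-2-yl}propyl]-3-methylfuran-2-yl}-7-methyl-3,4-dihydronaphthalen-1(2H)-one, via aryllithium 26 (not isolated), via tetrahedral adduct 27 (not isolated)
Conditions: t-BuLi (2.2 equiv), THF, −78 °C; sat. aq. NH4Cl
Reagents that add atoms: none
Why: Parham cyclisation: bromine–lithium exchange is faster than attack of t-BuLi on the amide, the aryllithium acylates itself on the Weinreb amide in a 6-exo-trig closure, and the chelated tetrahedral adduct survives until work-up so that the tetralone is not attacked again; at −78 °C ring closure should outrun oxygen-to-carbon silyl migration from the benzylic silyl ether.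

Step 15
Reactants: 28 silyl-alkyne tetralone
Product: 29 (3S,4S)-5-(benzyloxy)-4-[(tert-butyldimethylsilyl)oxy]-3-{5-[(1R)-1-[(tert-butyldimethylsilyl)oxy]-3-(2-ethynyl-1,3-dioxolan-2-yl)propyl]-3-methylfuran-2-yl}-7-methyl-3,4-dihydronaphthalen-1(2H)-one
Conditions: K2CO3 (0.3 equiv), MeOH/THF (3:1), rt
Reagents that add atoms: none
Why: Base-catalysed methanolysis cleaves the C(sp)–Si bond selectively; alkyl silyl ethers, dioxolane and the tetralone, which has no stereocentre α to the carbonyl, are stable to K2CO3 in methanol.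

Step 16
Reactants: 29 furan–yne tetralone
Product: 31 (3R,4S)-5-(benzyloxy)-4-[(tert-butyldimethylsilyl)oxy]-3-[(4'R)-4'-[(tert-butyldimethylsilyl)oxy]-8'-hydroxy-6'-methyl-3',4'-dihydro-2'H-spiro[[1,3]dioxolane-2,1'-naphthalen]-7'-yl]-7-methyl-3,4-dihydronaphthalen-1(2H)-one, via arene oxide 30 (not isolated)
Conditions: Ph3PAuNTf2 (5 mol%), 4 Å MS, CH2Cl2 (0.02 M), rt
Reagents that add atoms: none
Why: Cationic monovalent gold activates the terminal alkyne, the unsubstituted C=C bond of the furan (future C4a'–C5') attacks the internal alkyne carbon (future C8a') to give a cyclopropyl gold carbenoid, and this opens to a dienone carbene whose carbonyl oxygen adds to the carbene carbon, giving an oxepine in equilibrium with arene oxide 30; the epoxide opens at the fully substituted C7' and loss of the C8' proton gives the phenol. The closest known reaction is the gold-catalysed furan–yne phenol synthesis (Hashmi phenol synthesis), used here with an all-carbon four-atom tether on a trisubstituted furan. The carbocycle (C4a', C4', C3', C2', C1', C8a') closes by 6-exo-dig attack of the furan on the alkyne, and the benzene ring closes by 6π-electrocyclisation of the oxepine, which makes the C7'–C8' bond (formally the second bond of an intramolecular [4+2]). No stereocentre is created, and C3, C4 and C4' are spectators that cannot epimerise under these neutral conditions. The step needs chemoselectivity for furan attack and the correct oxygen position: the tether length and the gem-dialkoxy carbon next to the alkyne favour exo closure, both alcohols are silylated so that no oxygen nucleophile competes, and the oxygen must end on C8' because C7' carries carbon and cannot become a phenol.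

Step 17
Reactants: 31 benzyl-protected phenol
Product: 32 (3R,4S)-4-[(tert-butyldimethylsilyl)oxy]-3-[(4'R)-4'-[(tert-butyldimethylsilyl)oxy]-8'-hydroxy-6'-methyl-3',4'-dihydro-2'H-spiro[[1,3]dioxolane-2,1'-naphthalen]-7'-yl]-5-hydroxy-7-methyl-3,4-dihydronaphthalen-1(2H)-one
Conditions: H2 (1 atm), Pd/C (10 wt%), EtOAc, rt
Reagents that add atoms: none
Why: Hydrogenolysis of the aryl benzyl ether on palladium; the benzylic oxygens are silylated and C1' is a ketal, so neither benzylic C–O cleavage nor reduction at these positions is expected, and the reaction is stopped at full conversion to spare the C1 aryl ketone.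

Step 18
Reactants: 32 bis-silyl ketal diphenol
Product: 33 (3R,4S)-4-[(tert-butyldimethylsilyl)oxy]-3-[(5R)-5-[(tert-butyldimethylsilyl)oxy]-1-hydroxy-3-methyl-8-oxo-5,6,7,8-tetrahydronaphthalen-2-yl]-5-hydroxy-7-methyl-3,4-dihydronaphthalen-1(2H)-one
Conditions: 1 M aq. HCl/THF (1:4), rt
Reagents that add atoms: water, O
Why: Acid-catalysed hydrolysis of the dioxolane through an oxocarbenium ion stabilised by the ortho-hydroxyaryl ring gives the hydrogen-bonded C1' ketone; the benzylic oxygens are still silylated, which protects the 4-oxygenated tetralones from acid-induced dehydration, and any silyl ether lost here converges in step 19.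

Step 19
Reactants: 33 bis-silyl diketone
Product: 34 (3R,4S)-4,5-dihydroxy-3-[(5R)-1,5-dihydroxy-3-methyl-8-oxo-5,6,7,8-tetrahydronaphthalen-2-yl]-7-methyl-3,4-dihydronaphthalen-1(2H)-one (target; C4' = R in the primed numbering)
Conditions: HF·pyridine, THF, 0 °C → rt
Reagents that add atoms: none
Why: Fluoride cleaves both Si–O bonds (strong Si–F bond) under weakly acidic, non-basic conditions that should neither epimerise nor dehydrate the benzylic carbinols, giving the target with C3, C4 and C4' unchanged.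

**Compound list**

1 | 3-bromo-5-methylphenol | Cc1cc(O)cc(Br)c1 | starting material
2 | 1-(benzyloxy)-3-bromo-5-methylbenzene | Cc1cc(Br)cc(OCc2ccccc2)c1 | intermediate
3 | [2-(benzyloxy)-6-bromo-4-methylphenyl]lithium | [Li]c1c(Br)cc(C)cc1OCc1ccccc1 | intermediate (not isolated)
4 | lithium [2-(benzyloxy)-6-bromo-4-methylphenyl](dimethylamino)methanolate | CN(C)C(O[Li])c1c(Br)cc(C)cc1OCc1ccccc1 | intermediate (not isolated)
5 | 2-(benzyloxy)-6-bromo-4-methylbenzaldehyde | O=Cc1c(Br)cc(C)cc1OCc1ccccc1 | intermediate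
6 | 3-methylfuran-2-carbaldehyde | Cc1ccoc1C=O | starting material
7 | vinylmagnesium bromide | C=C[Mg]Br | starting material
8 | 1-(3-methylfuran-2-yl)prop-2-en-1-ol (racemic) | C=CC(O)c1occc1C | intermediate
9 | 2-[(2E)-3-(3-methylfuran-2-yl)prop-2-en-1-yl]-4,4,5,5-tetramethyl-1,3,2-dioxaborolane | Cc1ccoc1/C=C/CB1OC(C)(C)C(C)(C)O1 | intermediate
10 | pinacol borate ester of 11, 2-{[(1S,2S)-1-[2-(benzyloxy)-6-bromo-4-methylphenyl]-2-(3-methylfuran-2-yl)but-3-en-1-yl]oxy}-4,4,5,5-tetramethyl-1,3,2-dioxaborolane | C=C[C@H](c1occc1C)[C@H](OB1OC(C)(C)C(C)(C)O1)c1c(Br)cc(C)cc1OCc1ccccc1 | intermediate (not isolated)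
11 | (1S,2S)-1-[2-(benzyloxy)-6-bromo-4-methylphenyl]-2-(3-methylfuran-2-yl)but-3-en-1-ol (anti) | C=C[C@H](c1occc1C)[C@H](O)c1c(Br)cc(C)cc1OCc1ccccc1 | intermediate
12 | (1S,2S)-1-[2-(benzyloxy)-6-bromo-4-methylphenyl]-4-(9-borabicyclo[3.3.1]nonan-9-yl)-2-(3-methylfuran-2-yl)butan-1-ol (drawn with the hydroxyl free) | C1CCC2CCCC1B2CC[C@H](c1occc1C)[C@H](O)c1c(Br)cc(C)cc1OCc1ccccc1 | intermediate (not isolated)
13 | (1S,2S)-1-[2-(benzyloxy)-6-bromo-4-methylphenyl]-2-(3-methylfuran-2-yl)butane-1,4-diol | OCC[C@H](c1occc1C)[C@H](O)c1c(Br)cc(C)cc1OCc1ccccc1 | intermediate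
14 | (4S,5S)-5-[2-(benzyloxy)-6-bromo-4-methylphenyl]-4-(3-methylfuran-2-yl)oxolan-2-ol (anomer mixture) | OC1C[C@H](c2occc2C)[C@@H](c2c(Br)cc(C)cc2OCc2ccccc2)O1 | intermediate (not isolated)
15 | (4S,5S)-5-[2-(benzyloxy)-6-bromo-4-methylphenyl]-4-(3-methylfuran-2-yl)oxolan-2-one | O=C1C[C@H](c2occc2C)[C@@H](c2c(Br)cc(C)cc2OCc2ccccc2)O1 | intermediate
16 | succinic anhydride | O=C1CCC(=O)O1 | starting material
17 | bis(trimethylsilyl)acetylene | C[Si](C)(C)C#C[Si](C)(C)C | starting material
18 | 4-oxo-6-(trimethylsilyl)hex-5-ynoic acid | C[Si](C)(C)C#CC(=O)CCC(=O)O | intermediate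
19 | trimethylsilyl 3-{2-[(trimethylsilyl)ethynyl]-1,3-dioxolan-2-yl}propanoate | C[Si](C)(C)C#CC1(CCC(=O)O[Si](C)(C)C)OCCO1 | intermediate (not isolated)
20 | 3-{2-[(trimethylsilyl)ethynyl]-1,3-dioxolan-2-yl}propanoic acid | C[Si](C)(C)C#CC1(CCC(=O)O)OCCO1 | intermediate
21 | mixed anhydride of 20 with trifluoroacetic acid | C[Si](C)(C)C#CC1(CCC(=O)OC(=O)C(F)(F)F)OCCO1 | intermediate (not isolated)
22 | (4S,5S)-5-[2-(benzyloxy)-6-bromo-4-methylphenyl]-4-[3-methyl-5-(3-{2-[(trimethylsilyl)ethynyl]-1,3-dioxolan-2-yl}propanoyl)furan-2-yl]oxolan-2-one | O=C1C[C@H](c2oc(cc2C)C(=O)CCC2(OCCO2)C#C[Si](C)(C)C)[C@@H](c2c(Br)cc(C)cc2OCc2ccccc2)O1 | intermediate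
23 | (4S,5S)-5-[2-(benzyloxy)-6-bromo-4-methylphenyl]-4-{5-[(1R)-1-hydroxy-3-{2-[(trimethylsilyl)ethynyl]-1,3-dioxolan-2-yl}propyl]-3-methylfuran-2-yl}oxolan-2-one | O=C1C[C@H](c2oc(cc2C)[C@H](O)CCC2(OCCO2)C#C[Si](C)(C)C)[C@@H](c2c(Br)cc(C)cc2OCc2ccccc2)O1 | intermediate
24 | (3S,4S)-4-[2-(benzyloxy)-6-bromo-4-methylphenyl]-4-hydroxy-3-{5-[(1R)-1-hydroxy-3-{2-[(trimethylsilyl)ethynyl]-1,3-dioxolan-2-yl}propyl]-3-methylfuran-2-yl}-N-methoxy-N-methylbutanamide | CON(C)C(=O)C[C@H](c1oc(cc1C)[C@H](O)CCC1(OCCO1)C#C[Si](C)(C)C)[C@H](O)c1c(Br)cc(C)cc1OCc1ccccc1 | intermediate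
25 | (3S,4S)-4-[2-(benzyloxy)-6-bromo-4-methylphenyl]-4-[(tert-butyldimethylsilyl)oxy]-3-{5-[(1R)-1-[(tert-butyldimethylsilyl)oxy]-3-{2-[(trimethylsilyl)ethynyl]-1,3-dioxolan-2-yl}propyl]-3-methylfuran-2-yl}-N-methoxy-N-methylbutanamide | CON(C)C(=O)C[C@H](c1oc(cc1C)[C@H](O[Si](C)(C)C(C)(C)C)CCC1(OCCO1)C#C[Si](C)(C)C)[C@H](O[Si](C)(C)C(C)(C)C)c1c(Br)cc(C)cc1OCc1ccccc1 | intermediate
26 | aryllithium from 25 (lithium in place of bromine) | CON(C)C(=O)C[C@H](c1oc(cc1C)[C@H](O[Si](C)(C)C(C)(C)C)CCC1(OCCO1)C#C[Si](C)(C)C)[C@H](O[Si](C)(C)C(C)(C)C)c1c([Li])cc(C)cc1OCc1ccccc1 | intermediate (not isolated)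
27 | lithium alkoxide of the C1 N-methoxy-N-methyl hemiaminal of 28 (tetrahedral adduct, C1 unspecified) | Cc1cc(OCc5ccccc5)c2c(c1)C(O[Li])(N(C)OC)C[C@H](c3oc(cc3C)[C@H](O[Si](C)(C)C(C)(C)C)CCC4(OCCO4)C#C[Si](C)(C)C)[C@@H]2O[Si](C)(C)C(C)(C)C | intermediate (not isolated)
28 | (3S,4S)-5-(benzyloxy)-4-[(tert-butyldimethylsilyl)oxy]-3-{5-[(1R)-1-[(tert-butyldimethylsilyl)oxy]-3-{2-[(trimethylsilyl)ethynyl]-1,3-dioxolan-2-yl}propyl]-3-methylfuran-2-yl}-7-methyl-3,4-dihydronaphthalen-1(2H)-one | Cc1cc(OCc5ccccc5)c2c(c1)C(=O)C[C@H](c3oc(cc3C)[C@H](O[Si](C)(C)C(C)(C)C)CCC4(OCCO4)C#C[Si](C)(C)C)[C@@H]2O[Si](C)(C)C(C)(C)C | intermediate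
29 | (3S,4S)-5-(benzyloxy)-4-[(tert-butyldimethylsilyl)oxy]-3-{5-[(1R)-1-[(tert-butyldimethylsilyl)oxy]-3-(2-ethynyl-1,3-dioxolan-2-yl)propyl]-3-methylfuran-2-yl}-7-methyl-3,4-dihydronaphthalen-1(2H)-one (key-step precursor) | Cc1cc(OCc5ccccc5)c2c(c1)C(=O)C[C@H](c3oc(cc3C)[C@H](O[Si](C)(C)C(C)(C)C)CCC4(OCCO4)C#C)[C@@H]2O[Si](C)(C)C(C)(C)C | intermediate
30 | arene oxide of ring B (7',8'-epoxide, valence tautomer of the oxepine; epoxide carbons unspecified) | Cc1cc(OCc5ccccc5)c2c(c1)C(=O)C[C@H](C36OC6C4=C(C=C3C)[C@H](O[Si](C)(C)C(C)(C)C)CCC47OCCO7)[C@@H]2O[Si](C)(C)C(C)(C)C | intermediate (not isolated)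
31 | (3R,4S)-5-(benzyloxy)-4-[(tert-butyldimethylsilyl)oxy]-3-[(4'R)-4'-[(tert-butyldimethylsilyl)oxy]-8'-hydroxy-6'-methyl-3',4'-dihydro-2'H-spiro[[1,3]dioxolane-2,1'-naphthalen]-7'-yl]-7-methyl-3,4-dihydronaphthalen-1(2H)-one (key-step product) | Cc1cc(OCc5ccccc5)c2c(c1)C(=O)C[C@H](c3c(C)cc6c(c3O)C4(OCCO4)CC[C@H]6O[Si](C)(C)C(C)(C)C)[C@@H]2O[Si](C)(C)C(C)(C)C | intermediate
32 | (3R,4S)-4-[(tert-butyldimethylsilyl)oxy]-3-[(4'R)-4'-[(tert-butyldimethylsilyl)oxy]-8'-hydroxy-6'-methyl-3',4'-dihydro-2'H-spiro[[1,3]dioxolane-2,1'-naphthalen]-7'-yl]-5-hydroxy-7-methyl-3,4-dihydronaphthalen-1(2H)-one | Cc1cc(O)c2c(c1)C(=O)C[C@H](c3c(C)cc6c(c3O)C4(OCCO4)CC[C@H]6O[Si](C)(C)C(C)(C)C)[C@@H]2O[Si](C)(C)C(C)(C)C | intermediate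
33 | (3R,4S)-4-[(tert-butyldimethylsilyl)oxy]-3-[(5R)-5-[(tert-butyldimethylsilyl)oxy]-1-hydroxy-3-methyl-8-oxo-5,6,7,8-tetrahydronaphthalen-2-yl]-5-hydroxy-7-methyl-3,4-dihydronaphthalen-1(2H)-one | Cc1cc(O)c2c(c1)C(=O)C[C@H](c1c(C)cc3c(c1O)C(=O)CC[C@H]3O[Si](C)(C)C(C)(C)C)[C@@H]2O[Si](C)(C)C(C)(C)C | intermediate
34 | (3R,4S)-4,5-dihydroxy-3-[(5R)-1,5-dihydroxy-3-methyl-8-oxo-5,6,7,8-tetrahydronaphthalen-2-yl]-7-methyl-3,4-dihydronaphthalen-1(2H)-one | Cc1cc(O)c2c(c1)C(=O)C[C@H](c1c(C)cc3c(c1O)C(=O)CC[C@H]3O)[C@@H]2O | target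

**Totals.** 19 steps in all. The longest linear sequence is 15 steps (steps 1, 2, 5, 6, 7 and 10–19 from 3-bromo-5-methylphenol; the furan branch through steps 3 and 4 is equally long).

**Steps most likely to fail**

1. Step 16 (gold isomerisation). The gold-activated alkyne may be consumed before the furan closes on it: the 6-exo attack through an all-carbon tether next to the crowded, rigid ring A may be slow, so that hydration, oligomerisation or participation of a dioxolane oxygen takes over. Fallback: build ring B one stage earlier and close ring A last. Setting out from 25, K2CO3 in MeOH removes the alkynyl silyl group to give the terminal alkyne amide F1. Ph3PAuNTf2 in CH2Cl2 then runs the same furan–yne isomerisation on this flexible, ketone-free substrate, through the arene oxide F2 (not isolated), to the phenol amide F3. t-BuLi (3.2 equiv, THF, −78 °C; the first equivalent deprotonates the phenol) gives the dilithio species F4 (not isolated), which closes ring A through the tetrahedral adduct F5 (not isolated). Aqueous work-up brings the route back at 31.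

2. Step 5 (asymmetric allylboration). Facial discrimination may be weak, or the catalysed pathway so slow that uncatalysed racemic addition competes, because the aldehyde has two ortho substituents and the boronate a conjugated γ-heteroaryl group. Fallback: resolution in place of asymmetric catalysis. Setting out from 5 and 9, the uncatalysed allylboration (toluene, rt to 50 °C) still passes through the closed chair and should give the racemic anti product. This is borate 10 together with its enantiomer F6 (not isolated) and, after aqueous work-up, alcohol 11 together with its enantiomer F7. Preparative chromatography on a chiral stationary phase separates the two, and the route is rejoined at 11.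

3. Step 10 (furan acylation). The acylating agent may be lost by attack of a dioxolane oxygen on the mixed anhydride, or the ketal cleaved by the acid released, before the furan is acylated. Fallback: formylation, Grignard addition and oxidation in place of direct acylation. Setting out from 15, Vilsmeier–Haack formylation (POCl3, DMF; then aq. NaOAc) gives, via the iminium chloride F8 (not isolated), the 5-formylfuran lactone F9. The nucleophile is made from 3-bromopropanoyl chloride and 17 (AlCl3, CH2Cl2), which give the bromo ynone F10; ketalisation as in step 9 gives the bromide F11, and Mg in THF converts it into the Grignard reagent F12. Addition of F12 to F9 at −78 °C (the aldehyde reacts before the lactone) gives the carbinol F13 as an epimer mixture, and Dess–Martin periodinane oxidation brings the route back at 22.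

**Further compounds**

F1 | step 16 | (3S,4S)-4-[2-(benzyloxy)-6-bromo-4-methylphenyl]-4-[(tert-butyldimethylsilyl)oxy]-3-{5-[(1R)-1-[(tert-butyldimethylsilyl)oxy]-3-(2-ethynyl-1,3-dioxolan-2-yl)propyl]-3-methylfuran-2-yl}-N-methoxy-N-methylbutanamide | CON(C)C(=O)C[C@H](c1oc(cc1C)[C@H](O[Si](C)(C)C(C)(C)C)CCC1(OCCO1)C#C)[C@H](O[Si](C)(C)C(C)(C)C)c1c(Br)cc(C)cc1OCc1ccccc1
F2 | step 16 | arene oxide of ring B formed from F1 (7',8'-epoxide, epoxide carbons unspecified; not isolated) | CON(C)C(=O)C[C@H](C36OC6C4=C(C=C3C)[C@H](O[Si](C)(C)C(C)(C)C)CCC47OCCO7)[C@H](O[Si](C)(C)C(C)(C)C)c1c(Br)cc(C)cc1OCc1ccccc1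
F3 | step 16 | (3R,4S)-4-[2-(benzyloxy)-6-bromo-4-methylphenyl]-4-[(tert-butyldimethylsilyl)oxy]-3-[(4'R)-4'-[(tert-butyldimethylsilyl)oxy]-8'-hydroxy-6'-methyl-3',4'-dihydro-2'H-spiro[[1,3]dioxolane-2,1'-naphthalen]-7'-yl]-N-methoxy-N-methylbutanamide | CON(C)C(=O)C[C@H](c1c(C)cc2c(c1O)C1(OCCO1)CC[C@H]2O[Si](C)(C)C(C)(C)C)[C@H](O[Si](C)(C)C(C)(C)C)c1c(Br)cc(C)cc1OCc1ccccc1
F4 | step 16 | dilithio species from F3 (lithium phenoxide, lithium in place of bromine; not isolated) | CON(C)C(=O)C[C@H](c1c(C)cc2c(c1O[Li])C1(OCCO1)CC[C@H]2O[Si](C)(C)C(C)(C)C)[C@H](O[Si](C)(C)C(C)(C)C)c1c([Li])cc(C)cc1OCc1ccccc1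
F5 | step 16 | dilithium salt of the C1 N-methoxy-N-methyl hemiaminal of 31 (tetrahedral adduct, C1 unspecified; not isolated) | Cc1cc(OCc5ccccc5)c2c(c1)C(O[Li])(N(C)OC)C[C@H](c3c(C)cc6c(c3O[Li])C4(OCCO4)CC[C@H]6O[Si](C)(C)C(C)(C)C)[C@@H]2O[Si](C)(C)C(C)(C)C
F6 | step 5 | enantiomer of borate 10, 2-{[(1R,2R)-1-[2-(benzyloxy)-6-bromo-4-methylphenyl]-2-(3-methylfuran-2-yl)but-3-en-1-yl]oxy}-4,4,5,5-tetramethyl-1,3,2-dioxaborolane (not isolated) | C=C[C@@H](c1occc1C)[C@@H](OB1OC(C)(C)C(C)(C)O1)c1c(Br)cc(C)cc1OCc1ccccc1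
F7 | step 5 | (1R,2R)-1-[2-(benzyloxy)-6-bromo-4-methylphenyl]-2-(3-methylfuran-2-yl)but-3-en-1-ol (enantiomer of 11) | C=C[C@@H](c1occc1C)[C@@H](O)c1c(Br)cc(C)cc1OCc1ccccc1
F8 | step 10 | N-({5-[(2S,3S)-2-[2-(benzyloxy)-6-bromo-4-methylphenyl]-5-oxooxolan-3-yl]-4-methylfuran-2-yl}methylidene)-N-methylmethanaminium chloride (not isolated) | O=C1C[C@H](c2oc(C=[N+](C)C)cc2C)[C@@H](c2c(Br)cc(C)cc2OCc2ccccc2)O1.[Cl-]
F9 | step 10 | 5-[(2S,3S)-2-[2-(benzyloxy)-6-bromo-4-methylphenyl]-5-oxooxolan-3-yl]-4-methylfuran-2-carbaldehyde | O=C1C[C@H](c2oc(C=O)cc2C)[C@@H](c2c(Br)cc(C)cc2OCc2ccccc2)O1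
F10 | step 10 | 1-bromo-5-(trimethylsilyl)pent-4-yn-3-one | C[Si](C)(C)C#CC(=O)CCBr
F11 | step 10 | 2-(2-bromoethyl)-2-[(trimethylsilyl)ethynyl]-1,3-dioxolane | C[Si](C)(C)C#CC1(CCBr)OCCO1
F12 | step 10 | (2-{2-[(trimethylsilyl)ethynyl]-1,3-dioxolan-2-yl}ethyl)magnesium bromide (not isolated) | C[Si](C)(C)C#CC1(CC[Mg]Br)OCCO1
F13 | step 10 | (4S,5S)-5-[2-(benzyloxy)-6-bromo-4-methylphenyl]-4-[5-(1-hydroxy-3-{2-[(trimethylsilyl)ethynyl]-1,3-dioxolan-2-yl}propyl)-3-methylfuran-2-yl]oxolan-2-one (carbinol epimers) | O=C1C[C@H](c2oc(cc2C)C(O)CCC2(OCCO2)C#C[Si](C)(C)C)[C@@H](c2c(Br)cc(C)cc2OCc2ccccc2)O1
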